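**Retrosynthetic overview**
- The target comes from O‑sulfation and ester hydrolysis of a C‑7 hydroxy dienoate, whose side chain is made by a vinylogous Horner–Wadsworth–Emmons reaction on the C‑1 aldehyde.
- The C‑1 aldehyde comes from methanolysis, with epimerisation at C‑1, of a bridged δ‑lactone that ties O‑7 to the C‑1 carbonyl.
- That lactone comes from an intramolecular Diels–Alder reaction of a triene tethered to C‑6 of a trans‑5,6‑disubstituted 5,6‑dihydropyran‑2‑one. The lactone ring is made first, rings A (cyclohexene) and B (cyclohexane) then form together in this one step, and the lactone is opened afterwards.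
- The triene lactone comes from Negishi coupling of an (E)‑vinyl iodide lactone with a dienylzinc reagent made from tiglaldehyde; the lactone comes from a Still–Gennari Z‑olefination and lactonisation.
- The anti Me/OH pair comes from ketoreductase reduction of an achiral β‑keto ester (first stereocentre), followed by Fráter–Seebach methylation.

Assumption: the target is drawn as the free acid (sulfuric monoester and carboxylic acid); it is built as its salt and protonated in the last operation. In SMILES of zirconium species the C5H5 ligands are written as σ‑bonded rings.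

**Route**

Step 1
Reactants: 1 methyl acetoacetate; 2 3-bromo-1-(trimethylsilyl)prop-1-yne
Product: 4 methyl 3-oxo-7-(trimethylsilyl)hept-6-ynoate, via sodium lithium dianion 3 (not isolated)
Conditions: NaH, THF, 0 °C; n-BuLi, 0 °C; then 2, −78 → 0 °C; aq. HCl
Reagents that add atoms: none
Why: Weiler dianion alkylation, in which the more basic γ‑carbanion of the acetoacetate dianion is alkylated selectively by the propargylic bromide (SN2) and the silyl cap protects the alkyne C–H.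

Step 2
Reactants: 4 methyl 3-oxo-7-(trimethylsilyl)hept-6-ynoate
Product: 5 methyl (3R)-3-hydroxy-7-(trimethylsilyl)hept-6-ynoate
Conditions: ketoreductase (NADPH-dependent, (R)-selective), NADP+ (cat.), i-PrOH, phosphate buffer pH 7, 30 °C
Reagents that add atoms: none
Why: Ketoreductase-catalysed asymmetric reduction, in which the enzyme delivers hydride from NADPH (recycled by i-PrOH) to one face of the prochiral ketone and so sets the first stereocentre (future C‑7, R) in very high ee.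

Step 3
Reactants: 5 methyl (3R)-3-hydroxy-7-(trimethylsilyl)hept-6-ynoate
Product: 7 methyl (2R,3R)-3-hydroxy-2-methyl-7-(trimethylsilyl)hept-6-ynoate, via dilithium alkoxide enolate 6 (not isolated)
Conditions: LiN(i-Pr)2 (2.2 equiv), THF, −78 → −20 °C; MeI, DMPU, −78 → 0 °C; aq. HCl
Reagents that add atoms: iodomethane, CI
Why: Fráter–Seebach alkylation, in which the chelated dilithium alkoxide–enolate is methylated anti to the carbinol side chain and gives the anti (2R,3R) ester (future C‑8 methyl).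

Step 4
Reactants: 7 methyl (2R,3R)-3-hydroxy-2-methyl-7-(trimethylsilyl)hept-6-ynoate
Product: 8 methyl (2R,3R)-3-hydroxy-2-methylhept-6-ynoate
Conditions: K2CO3 (cat.), MeOH, 0 °C
Reagents that add atoms: none
Why: Protodesilylation of the C(sp)–Si bond by methanolysis under catalytic carbonate, which is too mild at 0 °C to epimerise or cleave the β‑hydroxy ester.

Step 5
Reactants: 8 methyl (2R,3R)-3-hydroxy-2-methylhept-6-ynoate
Product: 9 methyl (2R,3R)-3-[(tert-butyldimethylsilyl)oxy]-2-methylhept-6-ynoate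
Conditions: TBSOTf, 2,6-lutidine, CH2Cl2, −78 → 0 °C
Reagents that add atoms: tert-butyldimethylsilyl trifluoromethanesulfonate, CC(C)(C)[Si](C)(C)OS(=O)(=O)C(F)(F)F
Why: Silylation of the secondary alcohol with a silyl triflate protects it for the hydride and base steps ahead.

Step 6
Reactants: 9 methyl (2R,3R)-3-[(tert-butyldimethylsilyl)oxy]-2-methylhept-6-ynoate
Product: 11 methyl (2R,3R,6E)-3-[(tert-butyldimethylsilyl)oxy]-7-iodo-2-methylhept-6-enoate, via alkenylzirconocene chloride 10 (not isolated)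
Conditions: Cp2Zr(H)Cl, THF, rt; then I2, 0 °C
Reagents that add atoms: iodine, II
Why: Hydrozirconation–iodination, in which syn addition of Zr–H with Zr on the terminal carbon and iodinolysis with retention give only the E‑vinyl iodide while the ester is left alone at room temperature.

Step 7
Reactants: 11 methyl (2R,3R,6E)-3-[(tert-butyldimethylsilyl)oxy]-7-iodo-2-methylhept-6-enoate
Product: 12 (2S,3R,6E)-3-[(tert-butyldimethylsilyl)oxy]-7-iodo-2-methylhept-6-en-1-ol
Conditions: i-Bu2AlH (2.5 equiv), CH2Cl2, −78 → 0 °C; aq. potassium sodium tartrate (KNaC4H4O6)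
Reagents that add atoms: none
Why: Full ester reduction with i-Bu2AlH to the primary alcohol is more dependable than stopping at the aldehyde, and the vinyl iodide and silyl ether are inert.

Step 8
Reactants: 12 (2S,3R,6E)-3-[(tert-butyldimethylsilyl)oxy]-7-iodo-2-methylhept-6-en-1-ol
Product: 13 (2R,3R,6E)-3-[(tert-butyldimethylsilyl)oxy]-7-iodo-2-methylhept-6-enal
Conditions: Dess–Martin periodinane, CH2Cl2, 0 °C → rt
Reagents that add atoms: none
Why: Dess–Martin oxidation gives the α‑chiral aldehyde under near-neutral conditions without epimerisation, and it is used at once.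

Step 9
Reactants: 13 (2R,3R,6E)-3-[(tert-butyldimethylsilyl)oxy]-7-iodo-2-methylhept-6-enal; 14 methyl 2-[bis(2,2,2-trifluoroethoxy)phosphoryl]acetate
Product: 16 methyl (2Z,4S,5R,8E)-5-[(tert-butyldimethylsilyl)oxy]-9-iodo-4-methylnona-2,8-dienoate, via potassium phosphonate carbanion 15 (not isolated)
Conditions: 14, KN(SiMe3)2, 18-crown-6, THF, −78 °C; then 13
Reagents that add atoms: none
Why: Still–Gennari variant of the Horner–Wadsworth–Emmons olefination, in which the trifluoroethyl phosphonate with a dissociated potassium counter-ion eliminates fast from the kinetic adduct and gives the Z‑enoate.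

Step 10
Reactants: 16 methyl (2Z,4S,5R,8E)-5-[(tert-butyldimethylsilyl)oxy]-9-iodo-4-methylnona-2,8-dienoate
Product: 18 (5S,6R)-6-[(3E)-4-iodobut-3-en-1-yl]-5-methyl-5,6-dihydro-2H-pyran-2-one, via hydroxy Z-enoate 17 (not isolated)
Conditions: 48% aq. HF, MeCN, 0 °C → rt; then PPTS (cat.), PhH, 50 °C
Reagents that add atoms: none
Why: Desilylation then acid-catalysed lactonisation (transesterification), in which the Z geometry holds the δ‑hydroxyl next to the ester so the trans‑5,6‑disubstituted dihydropyranone closes with both stereocentres untouched.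

Step 11
Reactants: 19 (2E)-2-methylbut-2-enal (tiglaldehyde)
Product: 20 (3E)-1,1-dibromo-3-methylpenta-1,3-diene
Conditions: CBr4, PPh3, CH2Cl2, 0 °C
Reagents that add atoms: carbon tetrabromide, BrC(Br)(Br)Br
Why: Corey–Fuchs (Ramirez) dibromo-olefination, a Wittig-type reaction of Ph3P=CBr2 that carries the E trisubstituted alkene of tiglaldehyde through unchanged.

Step 12
Reactants: 20 (3E)-1,1-dibromo-3-methylpenta-1,3-diene
Product: 22 (4E)-4-methylhex-4-en-2-yne, via lithium acetylide 21 (not isolated)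
Conditions: n-BuLi (2.1 equiv), THF, −78 °C; then MeI, −78 °C → rt
Reagents that add atoms: iodomethane, CI
Why: Corey–Fuchs alkyne synthesis, in which Br/Li exchange, α‑elimination and 1,2‑shift give the lithium acetylide that is methylated in the same flask.

Step 13
Reactants: 18 (5S,6R)-6-[(3E)-4-iodobut-3-en-1-yl]-5-methyl-5,6-dihydro-2H-pyran-2-one; 22 (4E)-4-methylhex-4-en-2-yne
Product: 25 (5S,6R)-6-[(3E,5E,7E)-5,7-dimethylnona-3,5,7-trien-1-yl]-5-methyl-5,6-dihydro-2H-pyran-2-one, via dienylzirconocene chloride 23 (not isolated), via dienylzinc chloride 24 (not isolated)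
Conditions: 22, Cp2Zr(H)Cl, THF, 50 °C; ZnCl2, 0 °C; then 18, Pd(PPh3)4 (5 mol %), THF, rt
Reagents that add atoms: none
Why: Hydrozirconation–Negishi cross-coupling, in which syn Zr–H addition puts Zr on the less hindered methyl-bearing alkyne carbon and Zr→Zn transmetalation and Pd coupling retain both alkene geometries, giving the all‑E triene under neutral conditions that spare the base-sensitive lactone.

Step 14
Reactants: 25 (5S,6R)-6-[(3E,5E,7E)-5,7-dimethylnona-3,5,7-trien-1-yl]-5-methyl-5,6-dihydro-2H-pyran-2-one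
Product: 26 (1R,2S,4aS,7R,8S,8aS)-2-[(2E)-but-2-en-2-yl]-7-hydroxy-3,8-dimethyl-1,2,4a,5,6,7,8,8a-octahydronaphthalene-1-carboxylic acid 1,7-lactone
Conditions: PhMe (5 mM), BHT (cat.), 130 °C, sealed tube
Reagents that add atoms: none
Why: Intramolecular Diels–Alder reaction, in which the diene can only reach the lactone alkene face that carries the C‑6 tether (anti to the C‑5 methyl) and the endo transition state with a chair-like ring B gives the cis‑fused decalin with the target configuration at C‑2, C‑4a and C‑8a and the epimer at C‑1 (the exo mode would need a boat ring B).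

Step 15
Reactants: 26 (1R,2S,4aS,7R,8S,8aS)-2-[(2E)-but-2-en-2-yl]-7-hydroxy-3,8-dimethyl-1,2,4a,5,6,7,8,8a-octahydronaphthalene-1-carboxylic acid 1,7-lactone
Product: 28 methyl (1S,2S,4aS,7R,8S,8aS)-2-[(2E)-but-2-en-2-yl]-7-hydroxy-3,8-dimethyl-1,2,4a,5,6,7,8,8a-octahydronaphthalene-1-carboxylate, via cis hydroxy ester 27 (not isolated)
Conditions: NaOMe (3 equiv), MeOH, 65 °C, 24–48 h; AcOH
Reagents that add atoms: methanol, CO
Why: Methanolysis of the bridged lactone then base-mediated α‑epimerisation under thermodynamic control, which moves the C‑1 ester to the equatorial position trans to both neighbours where it can no longer re-lactonise (any residual cis ester closes back to 26 on work-up and is recycled).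

Step 16
Reactants: 28 methyl (1S,2S,4aS,7R,8S,8aS)-2-[(2E)-but-2-en-2-yl]-7-hydroxy-3,8-dimethyl-1,2,4a,5,6,7,8,8a-octahydronaphthalene-1-carboxylate
Product: 29 (1S,2S,4aS,7R,8S,8aR)-2-[(2E)-but-2-en-2-yl]-1-(hydroxymethyl)-3,8-dimethyl-1,2,4a,5,6,7,8,8a-octahydronaphthalen-7-ol
Conditions: LiAlH4, THF, 0 °C → rt
Reagents that add atoms: none
Why: Hydride reduction of the ester to the primary alcohol affects no stereocentre and no alkene.

Step 17
Reactants: 29 (1S,2S,4aS,7R,8S,8aR)-2-[(2E)-but-2-en-2-yl]-1-(hydroxymethyl)-3,8-dimethyl-1,2,4a,5,6,7,8,8a-octahydronaphthalen-7-ol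
Product: 30 (1S,2S,4aS,7R,8S,8aS)-2-[(2E)-but-2-en-2-yl]-7-hydroxy-3,8-dimethyl-1,2,4a,5,6,7,8,8a-octahydronaphthalene-1-carbaldehyde
Conditions: TEMPO (cat.), PhI(OAc)2, CH2Cl2, rt
Reagents that add atoms: none
Why: TEMPO/PhI(OAc)2 oxidation takes the primary alcohol much faster than the hindered axial secondary one and stops at the aldehyde, which is already the favoured C‑1 epimer and cannot form a lactol with the trans-disposed O‑7.

Step 18
Reactants: 30 (1S,2S,4aS,7R,8S,8aS)-2-[(2E)-but-2-en-2-yl]-7-hydroxy-3,8-dimethyl-1,2,4a,5,6,7,8,8a-octahydronaphthalene-1-carbaldehyde; 31 ethyl (2E)-4-(diethoxyphosphoryl)but-2-enoate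
Product: 33 ethyl (2E,4E)-5-[(1S,2S,4aS,7R,8S,8aR)-2-[(2E)-but-2-en-2-yl]-7-hydroxy-3,8-dimethyl-1,2,4a,5,6,7,8,8a-octahydronaphthalen-1-yl]penta-2,4-dienoate, via lithium phosphonate carbanion 32 (not isolated)
Conditions: 31 (2.5 equiv), LiN(SiMe3)2, THF, −78 °C; then 30, −78 → 0 °C
Reagents that add atoms: none
Why: Vinylogous Horner–Wadsworth–Emmons olefination with the stabilised phosphonocrotonate anion gives the (2E,4E)-dienoate, and the excess reagent covers the free hydroxyl as its alkoxide.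

Step 19
Reactants: 33 ethyl (2E,4E)-5-[(1S,2S,4aS,7R,8S,8aR)-2-[(2E)-but-2-en-2-yl]-7-hydroxy-3,8-dimethyl-1,2,4a,5,6,7,8,8a-octahydronaphthalen-1-yl]penta-2,4-dienoate
Product: 35 sodium (1S,2S,4aS,7R,8S,8aR)-2-[(2E)-but-2-en-2-yl]-1-[(1E,3E)-5-ethoxy-5-oxopenta-1,3-dien-1-yl]-3,8-dimethyl-1,2,4a,5,6,7,8,8a-octahydronaphthalen-7-yl sulfate, via pyridinium sulfate 34 (not isolated)
Conditions: SO3·pyridine (5 equiv), pyridine, 50 °C; then aq. NaHCO3
Reagents that add atoms: sulfur trioxide–pyridine complex, O=S(=O)([O-])[n+]1ccccc1; sodium hydrogen carbonate, [Na+].OC([O-])=O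
Why: O‑sulfation of the secondary alcohol by SO3 transfer from the pyridine complex, then cation exchange to the stable sodium salt, with the alkenes untouched by this mild electrophile.

Step 20
Reactants: 35 sodium (1S,2S,4aS,7R,8S,8aR)-2-[(2E)-but-2-en-2-yl]-1-[(1E,3E)-5-ethoxy-5-oxopenta-1,3-dien-1-yl]-3,8-dimethyl-1,2,4a,5,6,7,8,8a-octahydronaphthalen-7-yl sulfate
Product: 37 (2E,4E)-5-[(1S,2S,4aS,7R,8S,8aR)-2-[(2E)-but-2-en-2-yl]-3,8-dimethyl-7-(sulfooxy)-1,2,4a,5,6,7,8,8a-octahydronaphthalen-1-yl]penta-2,4-dienoic acid, via lithium sodium carboxylate 36 (not isolated)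
Conditions: LiOH, THF/H2O, rt; then aq. HCl to pH 2, 0 °C, immediate extraction
Reagents that add atoms: lithium hydroxide, [Li+].[OH-]
Why: Saponification of the dienoate (alkyl sulfate monoesters survive aqueous base) then brief cold acidification gives the free acid form of the target.

**Compound list**
1 | methyl acetoacetate | COC(=O)CC(C)=O | starting material
2 | 3-bromo-1-(trimethylsilyl)prop-1-yne | C[Si](C)(C)C#CCBr | starting material
3 | sodium lithium dianion (dienolate) of 1 | C=C([O-])C=C([O-])OC.[Na+].[Li+] | intermediate (not isolated)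
4 | methyl 3-oxo-7-(trimethylsilyl)hept-6-ynoate | COC(=O)CC(=O)CCC#C[Si](C)(C)C | intermediate
5 | methyl (3R)-3-hydroxy-7-(trimethylsilyl)hept-6-ynoate | COC(=O)C[C@H](O)CCC#C[Si](C)(C)C | intermediate
6 | dilithium alkoxide enolate of 5 | C[Si](C)(C)C#CCC[C@@H]([O-])C=C([O-])OC.[Li+].[Li+] | intermediate (not isolated)
7 | methyl (2R,3R)-3-hydroxy-2-methyl-7-(trimethylsilyl)hept-6-ynoate | C[Si](C)(C)C#CCC[C@@H](O)[C@@H](C)C(=O)OC | intermediate
8 | methyl (2R,3R)-3-hydroxy-2-methylhept-6-ynoate | C#CCC[C@@H](O)[C@@H](C)C(=O)OC | intermediate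
9 | methyl (2R,3R)-3-[(tert-butyldimethylsilyl)oxy]-2-methylhept-6-ynoate | C#CCC[C@@H](O[Si](C)(C)C(C)(C)C)[C@@H](C)C(=O)OC | intermediate
10 | (E)-alkenylzirconocene chloride from 9 | Cl[Zr](/C=C/CC[C@@H](O[Si](C)(C)C(C)(C)C)[C@@H](C)C(=O)OC)(C1C=CC=C1)C1C=CC=C1 | intermediate (not isolated)
11 | methyl (2R,3R,6E)-3-[(tert-butyldimethylsilyl)oxy]-7-iodo-2-methylhept-6-enoate | I/C=C/CC[C@@H](O[Si](C)(C)C(C)(C)C)[C@@H](C)C(=O)OC | intermediate
12 | (2S,3R,6E)-3-[(tert-butyldimethylsilyl)oxy]-7-iodo-2-methylhept-6-en-1-ol | I/C=C/CC[C@@H](O[Si](C)(C)C(C)(C)C)[C@@H](C)CO | intermediate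
13 | (2R,3R,6E)-3-[(tert-butyldimethylsilyl)oxy]-7-iodo-2-methylhept-6-enal | I/C=C/CC[C@@H](O[Si](C)(C)C(C)(C)C)[C@@H](C)C=O | intermediate
14 | methyl 2-[bis(2,2,2-trifluoroethoxy)phosphoryl]acetate | COC(=O)CP(=O)(OCC(F)(F)F)OCC(F)(F)F | starting material
15 | potassium carbanion of 14 | COC(=O)[CH-]P(=O)(OCC(F)(F)F)OCC(F)(F)F.[K+] | intermediate (not isolated)
16 | methyl (2Z,4S,5R,8E)-5-[(tert-butyldimethylsilyl)oxy]-9-iodo-4-methylnona-2,8-dienoate | I/C=C/CC[C@@H](O[Si](C)(C)C(C)(C)C)[C@@H](C)/C=C\C(=O)OC | intermediate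
17 | methyl (2Z,4S,5R,8E)-5-hydroxy-9-iodo-4-methylnona-2,8-dienoate | I/C=C/CC[C@@H](O)[C@@H](C)/C=C\C(=O)OC | intermediate (not isolated)
18 | (5S,6R)-6-[(3E)-4-iodobut-3-en-1-yl]-5-methyl-5,6-dihydro-2H-pyran-2-one | I/C=C/CC[C@H]1OC(=O)C=C[C@@H]1C | intermediate
19 | (2E)-2-methylbut-2-enal (tiglaldehyde) | C/C=C(\C)C=O | starting material
20 | (3E)-1,1-dibromo-3-methylpenta-1,3-diene | C/C=C(\C)C=C(Br)Br | intermediate
21 | lithium (3E)-3-methylpent-3-en-1-yn-1-ide | C/C=C(\C)C#C[Li] | intermediate (not isolated)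
22 | (4E)-4-methylhex-4-en-2-yne | C/C=C(\C)C#CC | intermediate
23 | [(2E,4E)-4-methylhexa-2,4-dien-2-yl]zirconocene chloride | C/C=C(\C)/C=C(\C)[Zr](Cl)(C1C=CC=C1)C1C=CC=C1 | intermediate (not isolated)
24 | [(2E,4E)-4-methylhexa-2,4-dien-2-yl]zinc chloride | C/C=C(\C)/C=C(\C)[Zn]Cl | intermediate (not isolated)
25 | (5S,6R)-6-[(3E,5E,7E)-5,7-dimethylnona-3,5,7-trien-1-yl]-5-methyl-5,6-dihydro-2H-pyran-2-one | C/C=C(\C)/C=C(\C)/C=C/CC[C@H]1OC(=O)C=C[C@@H]1C | intermediate
26 | (1R,2S,4aS,7R,8S,8aS)-2-[(2E)-but-2-en-2-yl]-7-hydroxy-3,8-dimethyl-1,2,4a,5,6,7,8,8a-octahydronaphthalene-1-carboxylic acid 1,7-lactone | C/C=C(\C)[C@H]1C(C)=C[C@H]2CC[C@H]3OC(=O)[C@@H]1[C@@H]2[C@@H]3C | intermediate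
27 | methyl (1R,2S,4aS,7R,8S,8aS)-2-[(2E)-but-2-en-2-yl]-7-hydroxy-3,8-dimethyl-1,2,4a,5,6,7,8,8a-octahydronaphthalene-1-carboxylate (cis hydroxy ester) | C/C=C(\C)[C@H]1C(C)=C[C@H]2CC[C@@H](O)[C@@H](C)[C@H]2[C@H]1C(=O)OC | intermediate (not isolated)
28 | methyl (1S,2S,4aS,7R,8S,8aS)-2-[(2E)-but-2-en-2-yl]-7-hydroxy-3,8-dimethyl-1,2,4a,5,6,7,8,8a-octahydronaphthalene-1-carboxylate | C/C=C(\C)[C@H]1C(C)=C[C@H]2CC[C@@H](O)[C@@H](C)[C@H]2[C@@H]1C(=O)OC | intermediate
29 | (1S,2S,4aS,7R,8S,8aR)-2-[(2E)-but-2-en-2-yl]-1-(hydroxymethyl)-3,8-dimethyl-1,2,4a,5,6,7,8,8a-octahydronaphthalen-7-ol | C/C=C(\C)[C@H]1C(C)=C[C@H]2CC[C@@H](O)[C@@H](C)[C@H]2[C@@H]1CO | intermediate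
30 | (1S,2S,4aS,7R,8S,8aS)-2-[(2E)-but-2-en-2-yl]-7-hydroxy-3,8-dimethyl-1,2,4a,5,6,7,8,8a-octahydronaphthalene-1-carbaldehyde | C/C=C(\C)[C@H]1C(C)=C[C@H]2CC[C@@H](O)[C@@H](C)[C@H]2[C@@H]1C=O | intermediate
31 | ethyl (2E)-4-(diethoxyphosphoryl)but-2-enoate (triethyl 4-phosphonocrotonate) | CCOC(=O)/C=C/CP(=O)(OCC)OCC | starting material
32 | lithium carbanion of 31 | CCOC(=O)/C=C/[CH-]P(=O)(OCC)OCC.[Li+] | intermediate (not isolated)
33 | ethyl (2E,4E)-5-[(1S,2S,4aS,7R,8S,8aR)-2-[(2E)-but-2-en-2-yl]-7-hydroxy-3,8-dimethyl-1,2,4a,5,6,7,8,8a-octahydronaphthalen-1-yl]penta-2,4-dienoate | C/C=C(\C)[C@H]1C(C)=C[C@H]2CC[C@@H](O)[C@@H](C)[C@H]2[C@@H]1/C=C/C=C/C(=O)OCC | intermediate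
34 | pyridinium salt of the C‑7 sulfate of 33 | C/C=C(\C)[C@H]1C(C)=C[C@H]2CC[C@@H](OS(=O)(=O)[O-])[C@@H](C)[C@H]2[C@@H]1/C=C/C=C/C(=O)OCC.c1cc[nH+]cc1 | intermediate (not isolated)
35 | sodium salt of the C‑7 sulfate of 33 | C/C=C(\C)[C@H]1C(C)=C[C@H]2CC[C@@H](OS(=O)(=O)[O-])[C@@H](C)[C@H]2[C@@H]1/C=C/C=C/C(=O)OCC.[Na+] | intermediate
36 | lithium sodium salt of the target (carboxylate and sulfate) | C/C=C(\C)[C@H]1C(C)=C[C@H]2CC[C@@H](OS(=O)(=O)[O-])[C@@H](C)[C@H]2[C@@H]1/C=C/C=C/C(=O)[O-].[Na+].[Li+] | intermediate (not isolated)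
37 | (2E,4E)-5-[(1S,2S,4aS,7R,8S,8aR)-2-[(2E)-but-2-en-2-yl]-3,8-dimethyl-7-(sulfooxy)-1,2,4a,5,6,7,8,8a-octahydronaphthalen-1-yl]penta-2,4-dienoic acid | C/C=C(\C)[C@H]1C(C)=C[C@H]2CC[C@@H](OS(=O)(=O)O)[C@@H](C)[C@H]2[C@@H]1/C=C/C=C/C(=O)O | target

**Totals**
Total step count: 20. Longest linear sequence: 18 steps (steps 1–10 and 13–20, from 1).

**Steps most likely to fail, with fallbacks**

Step 14 (intramolecular Diels–Alder reaction). The lactone may be too slow a dienophile at a temperature the triene tolerates, or the endo/exo ratio may be poor; this bridged-lactone cycloaddition is designed from first principles, not taken from a direct precedent. The fallback raises dienophile reactivity while keeping the lactone bridge that controls face and ring fusion. It sets out from aldehyde 13. Knoevenagel condensation with dimethyl malonate (TiCl4, pyridine, THF, 0 °C) gives dimethyl 2-[(2S,3R,6E)-3-[(tert-butyldimethylsilyl)oxy]-7-iodo-2-methylhept-6-en-1-ylidene]propanedioate F1. Aqueous HF in MeCN removes the silyl group and the hydroxyl closes onto the cis ester to give methyl (5S,6R)-6-[(3E)-4-iodobut-3-en-1-yl]-5-methyl-2-oxo-5,6-dihydro-2H-pyran-3-carboxylate F2. Negishi coupling with the zinc reagent 24 exactly as in step 13 gives methyl (5S,6R)-6-[(3E,5E,7E)-5,7-dimethylnona-3,5,7-trien-1-yl]-5-methyl-2-oxo-5,6-dihydro-2H-pyran-3-carboxylate F3. The doubly activated alkene should cyclise at 25–60 °C in toluene to the bridged lactone ester (1R,2S,4aR,7R,8S,8aS)-2-[(2E)-but-2-en-2-yl]-7-hydroxy-1-(methoxycarbonyl)-3,8-dimethyl-1,2,4a,5,6,7,8,8a-octahydronaphthalene-1-carboxylic acid 1,7-lactone F4. Krapcho demethoxycarbonylation (LiCl, wet DMSO, 130 °C) then gives 26, where the route resumes; the bridge fixes C‑1 in that step.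

Step 15 (methanolysis and C‑1 epimerisation). Enolisation of the hindered tertiary ester may be too slow, or the lactone may persist. The fallback moves the epimerisation to the aldehyde stage, where it is much easier, and sets out from 26. Aminolysis with MeNH(OMe)·HCl and Me3Al in CH2Cl2 gives (1R,2S,4aS,7R,8S,8aS)-2-[(2E)-but-2-en-2-yl]-7-hydroxy-N-methoxy-N,3,8-trimethyl-1,2,4a,5,6,7,8,8a-octahydronaphthalene-1-carboxamide F5. Silylation with TESOTf and 2,6-lutidine gives its 7-O-triethylsilyl ether F6. Reduction with i-Bu2AlH in THF at −78 °C gives (1R,2S,4aS,7R,8S,8aS)-2-[(2E)-but-2-en-2-yl]-3,8-dimethyl-7-[(triethylsilyl)oxy]-1,2,4a,5,6,7,8,8a-octahydronaphthalene-1-carbaldehyde F7. DBU in CH2Cl2 equilibrates it to the C‑1 epimer (1S,2S,4aS,7R,8S,8aS)-2-[(2E)-but-2-en-2-yl]-3,8-dimethyl-7-[(triethylsilyl)oxy]-1,2,4a,5,6,7,8,8a-octahydronaphthalene-1-carbaldehyde F8. HF·pyridine then frees the hydroxyl to give 30, where the route resumes at step 18.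

Step 13 (hydrozirconation and Negishi coupling). Hydrozirconation of the internal enyne 22 may give regioisomers, and 22 is volatile. The fallback builds the trisubstituted alkene by two stereoselective couplings on the gem-dibromide 20 instead, and sets out from 18. Pd-catalysed borylation (B2pin2, PdCl2(dppf), KOPh, PhMe, 50 °C) gives (5S,6R)-5-methyl-6-[(3E)-4-(4,4,5,5-tetramethyl-1,3,2-dioxaborolan-2-yl)but-3-en-1-yl]-5,6-dihydro-2H-pyran-2-one F9. Suzuki–Miyaura coupling with 20 (Pd(PPh3)4, TlOEt, THF/H2O, rt) replaces only the bromide trans to the butenyl group and gives (5S,6R)-6-[(3E,5Z,7E)-5-bromo-7-methylnona-3,5,7-trien-1-yl]-5-methyl-5,6-dihydro-2H-pyran-2-one F10. Negishi methylation with retention (MeZnCl, Pd(P(t-Bu)3)2, THF, rt) then gives 25, where the route resumes at step 14.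

**Further compounds**
F1 | step 14 | dimethyl 2-[(2S,3R,6E)-3-[(tert-butyldimethylsilyl)oxy]-7-iodo-2-methylhept-6-en-1-ylidene]propanedioate | I/C=C/CC[C@@H](O[Si](C)(C)C(C)(C)C)[C@@H](C)C=C(C(=O)OC)C(=O)OC
F2 | step 14 | methyl (5S,6R)-6-[(3E)-4-iodobut-3-en-1-yl]-5-methyl-2-oxo-5,6-dihydro-2H-pyran-3-carboxylate | I/C=C/CC[C@H]1OC(=O)C(C(=O)OC)=C[C@@H]1C
F3 | step 14 | methyl (5S,6R)-6-[(3E,5E,7E)-5,7-dimethylnona-3,5,7-trien-1-yl]-5-methyl-2-oxo-5,6-dihydro-2H-pyran-3-carboxylate | C/C=C(\C)/C=C(\C)/C=C/CC[C@H]1OC(=O)C(C(=O)OC)=C[C@@H]1C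
F4 | step 14 | (1R,2S,4aR,7R,8S,8aS)-2-[(2E)-but-2-en-2-yl]-7-hydroxy-1-(methoxycarbonyl)-3,8-dimethyl-1,2,4a,5,6,7,8,8a-octahydronaphthalene-1-carboxylic acid 1,7-lactone | C/C=C(\C)[C@H]1C(C)=C[C@H]2CC[C@H]3OC(=O)[C@]1(C(=O)OC)[C@@H]2[C@@H]3C
F5 | step 15 | (1R,2S,4aS,7R,8S,8aS)-2-[(2E)-but-2-en-2-yl]-7-hydroxy-N-methoxy-N,3,8-trimethyl-1,2,4a,5,6,7,8,8a-octahydronaphthalene-1-carboxamide | C/C=C(\C)[C@H]1C(C)=C[C@H]2CC[C@@H](O)[C@@H](C)[C@H]2[C@H]1C(=O)N(C)OC
F6 | step 15 | (1R,2S,4aS,7R,8S,8aS)-2-[(2E)-but-2-en-2-yl]-N-methoxy-N,3,8-trimethyl-7-[(triethylsilyl)oxy]-1,2,4a,5,6,7,8,8a-octahydronaphthalene-1-carboxamide | C/C=C(\C)[C@H]1C(C)=C[C@H]2CC[C@@H](O[Si](CC)(CC)CC)[C@@H](C)[C@H]2[C@H]1C(=O)N(C)OC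
F7 | step 15 | (1R,2S,4aS,7R,8S,8aS)-2-[(2E)-but-2-en-2-yl]-3,8-dimethyl-7-[(triethylsilyl)oxy]-1,2,4a,5,6,7,8,8a-octahydronaphthalene-1-carbaldehyde | C/C=C(\C)[C@H]1C(C)=C[C@H]2CC[C@@H](O[Si](CC)(CC)CC)[C@@H](C)[C@H]2[C@H]1C=O
F8 | step 15 | (1S,2S,4aS,7R,8S,8aS)-2-[(2E)-but-2-en-2-yl]-3,8-dimethyl-7-[(triethylsilyl)oxy]-1,2,4a,5,6,7,8,8a-octahydronaphthalene-1-carbaldehyde | C/C=C(\C)[C@H]1C(C)=C[C@H]2CC[C@@H](O[Si](CC)(CC)CC)[C@@H](C)[C@H]2[C@@H]1C=O
F9 | step 13 | (5S,6R)-5-methyl-6-[(3E)-4-(4,4,5,5-tetramethyl-1,3,2-dioxaborolan-2-yl)but-3-en-1-yl]-5,6-dihydro-2H-pyran-2-one | CC1(C)OB(/C=C/CC[C@H]2OC(=O)C=C[C@@H]2C)OC1(C)C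
F10 | step 13 | (5S,6R)-6-[(3E,5Z,7E)-5-bromo-7-methylnona-3,5,7-trien-1-yl]-5-methyl-5,6-dihydro-2H-pyran-2-one | C/C=C(\C)/C=C(\Br)/C=C/CC[C@H]1OC(=O)C=C[C@@H]1C
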